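**Plan**

- Ring numbering: C1'(CH3)=C2'H–C3'H(pyranone)–C4'H(iPr)–C5'H2–C6'H2. Retrosynthetic cuts, in order: the O–CH3 bond of a 4-methoxy ether; ring bond C6'–C1'; C1'=C2'; C5'=C6'; C3'–C4'; C2'–C3' (made as a nitroalkene); pyranone C3–C3'.
- Enabling feature: in the cyclohexene ring the alkene C1'=C2' lies next to the pyranone-bearing C3', and C1' is joined by a single bond to the plain methylene C6'. A (Z)-2-iodopropenyl group on C3' and a vinyl group on C4' can therefore only close at C6'–C1', with the alkene position fixed.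
- Forward: the chain is grown on the intact styrylpyranone (C3' by formylation, C2' by Henry condensation, C4'/C5' by Michael addition, C6' by methylenation, C1' and its methyl by iodo-olefination). The cyclohexene, the only new ring, is closed in the second-last step, and O-demethylation ends the route.
- Stereochemistry: C3' and C4' both arise in the amine-catalysed syn-selective Michael addition; the (2R,3S) adduct corresponds to the trans (1R,6R) ring. The alkene position comes from the (Z)-iodide, and the (E)-styryl unit is carried in with the starting pyranone.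

Key step: step 7

Assumption: pyranone 1 (the kavalactone desmethoxyyangonin) is purchased, and electrophilic substitution of 1 is taken to occur at C3, as it does in simpler 4-methoxy-2-pyranones.

**Route**

Step 1
Reactants: 1 4-methoxy-6-[(E)-2-phenylethenyl]-2H-pyran-2-one
Product: 3 4-methoxy-2-oxo-6-[(E)-2-phenylethenyl]-2H-pyran-3-carbaldehyde, via chloro(methoxy)methyl pyranone 2 (not isolated)
Conditions: Cl2CHOMe, TiCl4, CH2Cl2, 0 °C to rt; then ice-water
Reagents that add atoms: dichloromethyl methyl ether COC(Cl)Cl; water O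
Why: Rieche formylation: the chloro(methoxy)carbenium ion generated by TiCl4 should attack C3, the most electron-rich ring carbon (enol-ether β-carbon flanked by both oxygenated carbons), and aqueous work-up hydrolyses α-chloro ether 2 to the aldehyde, as is known for 4-methoxy-6-methyl-2-pyranone.

Step 2
Reactants: 3 4-methoxy-2-oxo-6-[(E)-2-phenylethenyl]-2H-pyran-3-carbaldehyde; 4 nitromethane
Product: 7 4-methoxy-3-[(E)-2-nitroethenyl]-6-[(E)-2-phenylethenyl]-2H-pyran-2-one, via nitroaldol 5 (not isolated), via nitroaldol mesylate 6 (not isolated)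
Conditions: MeNO2 (5 equiv), Et3N (0.1 equiv), THF, 0 °C to rt; evaporate; then MsCl, Et3N, CH2Cl2, −10 to 0 °C
Reagents that add atoms: none
Why: Henry (nitroaldol) addition to the non-enolisable, strongly electrophilic aldehyde, followed by mesylation and E1cB elimination, should give the thermodynamically preferred (E)-nitroalkene without exposing the 4-methoxy group to ammonia or primary amines.

Step 3
Reactants: 7 4-methoxy-3-[(E)-2-nitroethenyl]-6-[(E)-2-phenylethenyl]-2H-pyran-2-one; 8 3-methylbutanal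
Product: 9 (2R,3S)-3-{4-methoxy-2-oxo-6-[(E)-2-phenylethenyl]-2H-pyran-3-yl}-4-nitro-2-(propan-2-yl)butanal
Conditions: (S)-2-[diphenyl(trimethylsilyloxy)methyl]pyrrolidine (10 mol%), 4-nitrophenol (10 mol%), aldehyde in threefold excess, toluene, 0 °C to rt
Reagents that add atoms: none
Why: Enamine-catalysed Michael addition of an aldehyde to a β-(hetero)aryl nitroalkene, a pure addition in which every atom of 7 and of one molecule of 8 ends up in 9: the (E)-enamine of 8, shielded on one face by the diphenyl(silyloxy)methyl group, should add through an acyclic synclinal transition state, which sets C4' (R in 9) by catalyst control and C3' (S in 9) by the syn topicity of that transition state.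

Step 4
Reactants: 9 (2R,3S)-3-{4-methoxy-2-oxo-6-[(E)-2-phenylethenyl]-2H-pyran-3-yl}-4-nitro-2-(propan-2-yl)butanal
Product: 11 4-methoxy-3-[(2S,3S)-1-nitro-3-(propan-2-yl)pent-4-en-2-yl]-6-[(E)-2-phenylethenyl]-2H-pyran-2-one, via potassium nitronate 10 (not isolated)
Conditions: Ph3PCH3Br (3.0 equiv), KN(SiMe3)2 (2.8 equiv), THF, −78 to 0 °C; then aq. NH4Cl
Reagents that add atoms: methyltriphenylphosphonium bromide C[P+](c1ccccc1)(c1ccccc1)c1ccccc1.[Br-]
Why: Wittig methylenation, as practised on γ-nitro aldehydes from such Michael additions; the excess ylide parks the CH2NO2 group as nitronate 10, which should suppress retro-Michael cleavage and enolisation at C4', and ammonium chloride returns the nitroalkane.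

Step 5
Reactants: 11 4-methoxy-3-[(2S,3S)-1-nitro-3-(propan-2-yl)pent-4-en-2-yl]-6-[(E)-2-phenylethenyl]-2H-pyran-2-one
Product: 13 (2S,3S)-2-{4-methoxy-2-oxo-6-[(E)-2-phenylethenyl]-2H-pyran-3-yl}-3-(propan-2-yl)pent-4-enal, via sodium nitronate 12 (not isolated)
Conditions: NaOMe (1.05 equiv), MeOH, 0 °C; then aq. TiCl3 (4.5 equiv), NH4OAc (pH about 6), THF–H2O, 0 °C to rt; product used at once
Reagents that add atoms: water O
Why: Reductive Nef reaction: trivalent titanium reduces the nitronate to the imine, which hydrolyses to the aldehyde near neutral pH; these conditions should leave the vinyl, styryl and pyranone units alone and give the configurationally labile C3' little chance to epimerise.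

Step 6
Reactants: 13 (2S,3S)-2-{4-methoxy-2-oxo-6-[(E)-2-phenylethenyl]-2H-pyran-3-yl}-3-(propan-2-yl)pent-4-enal
Product: 14 3-[(2Z,4R,5S)-2-iodo-5-(propan-2-yl)hepta-2,6-dien-4-yl]-4-methoxy-6-[(E)-2-phenylethenyl]-2H-pyran-2-one
Conditions: Ph3PEtI, n-BuLi, THF, rt; I2, −78 °C; NaN(SiMe3)2, −78 to −20 °C; then 13, −78 to −20 °C
Reagents that add atoms: ethyltriphenylphosphonium iodide CC[P+](c1ccccc1)(c1ccccc1)c1ccccc1.[I-]; iodine [I][I]
Why: Stork–Zhao olefination with the α-iodoethylidene ylide, which converts α-branched aldehydes into (Z)-2-iodo-2-alkenes (iodine cis to the chain) under kinetic control; at −78 °C carbonyl addition should outrun deprotonation at C3'.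

Step 7
Reactants: 14 3-[(2Z,4R,5S)-2-iodo-5-(propan-2-yl)hepta-2,6-dien-4-yl]-4-methoxy-6-[(E)-2-phenylethenyl]-2H-pyran-2-one
Product: 16 4-methoxy-3-[(1R,6R)-3-methyl-6-(propan-2-yl)cyclohex-2-en-1-yl]-6-[(E)-2-phenylethenyl]-2H-pyran-2-one, via B-alkyl-9-BBN borane 15 (not isolated)
Conditions: 9-BBN (1.5 equiv), THF, 0 °C to rt; then PdCl2(dppf) [dppf = 1,1'-bis(diphenylphosphino)ferrocene] (10 mol%), AsPh3 (10 mol%), Cs2CO3 (3 equiv), DMF–THF–H2O, 0.01 M, rt to 45 °C
Reagents that add atoms: none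
Why: 9-BBN adds to the monosubstituted C5'=C6' alkene with boron on C6'; zerovalent palladium then inserts into the C1'–I bond, the carbonate-activated borate transfers C6' to palladium, and reductive elimination forms C6'–C1' with retention of the alkene geometry. The closest known reaction type is the intramolecular B-alkyl Suzuki–Miyaura coupling of ω-boryl alkenyl iodides, which makes five- and six-membered carbocycles. The cyclohexene closes by reductive elimination from a seven-membered alkyl(alkenyl)palladium ring, so the alkene stays inside the new ring at C1'=C2'. No stereocentre is formed; C3' and C4' are spectators and are not acidic towards carbonate. The step needs chemoselective hydroboration, which the far higher rate of 9-BBN with a terminal vinyl group than with 1,2-disubstituted, trisubstituted, halogen-bearing or pyranone double bonds should secure. It also needs iodine cis to C3', which the (Z)-iodide 14 provides; this makes six-ring closure geometrically possible and excludes any other alkene isomer.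

Step 8
Reactants: 16 4-methoxy-3-[(1R,6R)-3-methyl-6-(propan-2-yl)cyclohex-2-en-1-yl]-6-[(E)-2-phenylethenyl]-2H-pyran-2-one
Product: 18 4-hydroxy-3-[(1R,6R)-3-methyl-6-(propan-2-yl)cyclohex-2-en-1-yl]-6-[(E)-2-phenylethenyl]-2H-pyran-2-one, via lithium pyranolate 17 (not isolated)
Conditions: LiCl (10 equiv), DMF, 140 °C; then cold 1 M HCl
Reagents that add atoms: none
Why: SN2 demethylation by chloride at the O-methyl carbon of the vinylogous methyl carbonate releases the resonance-stabilised pyranolate; a non-acidic method is chosen because a protic or Lewis acid could add the freed 4-hydroxyl to the C1'=C2' alkene, and neither stereocentre is touched.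

**Compound list**

1 | 4-methoxy-6-[(E)-2-phenylethenyl]-2H-pyran-2-one | COc1cc(/C=C/c2ccccc2)oc(=O)c1 | starting material
2 | 3-[chloro(methoxy)methyl]-4-methoxy-6-[(E)-2-phenylethenyl]-2H-pyran-2-one (racemic at the new carbon) | COC(Cl)c1c(OC)cc(/C=C/c2ccccc2)oc1=O | intermediate
3 | 4-methoxy-2-oxo-6-[(E)-2-phenylethenyl]-2H-pyran-3-carbaldehyde | O=Cc1c(OC)cc(/C=C/c2ccccc2)oc1=O | intermediate
4 | nitromethane | C[N+](=O)[O-] | starting material
5 | 3-(1-hydroxy-2-nitroethyl)-4-methoxy-6-[(E)-2-phenylethenyl]-2H-pyran-2-one (racemic) | OC(C[N+](=O)[O-])c1c(OC)cc(/C=C/c2ccccc2)oc1=O | intermediate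
6 | 1-{4-methoxy-2-oxo-6-[(E)-2-phenylethenyl]-2H-pyran-3-yl}-2-nitroethyl methanesulfonate (racemic) | CS(=O)(=O)OC(C[N+](=O)[O-])c1c(OC)cc(/C=C/c2ccccc2)oc1=O | intermediate
7 | 4-methoxy-3-[(E)-2-nitroethenyl]-6-[(E)-2-phenylethenyl]-2H-pyran-2-one | [O-][N+](=O)/C=C/c1c(OC)cc(/C=C/c2ccccc2)oc1=O | intermediate
8 | 3-methylbutanal | CC(C)CC=O | starting material
9 | (2R,3S)-3-{4-methoxy-2-oxo-6-[(E)-2-phenylethenyl]-2H-pyran-3-yl}-4-nitro-2-(propan-2-yl)butanal | [O-][N+](=O)C[C@H](c1c(OC)cc(/C=C/c2ccccc2)oc1=O)[C@@H](C(C)C)C=O | intermediate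
10 | potassium nitronate of 11 (nitro-bearing carbon deprotonated; both stereocentres as in 11) | [K+].[O-][N+]([O-])=C[C@H](c1c(OC)cc(/C=C/c2ccccc2)oc1=O)[C@@H](C(C)C)C=C | intermediate
11 | 4-methoxy-3-[(2S,3S)-1-nitro-3-(propan-2-yl)pent-4-en-2-yl]-6-[(E)-2-phenylethenyl]-2H-pyran-2-one | [O-][N+](=O)C[C@H](c1c(OC)cc(/C=C/c2ccccc2)oc1=O)[C@@H](C(C)C)C=C | intermediate
12 | sodium nitronate of 11 (both stereocentres as in 11) | [Na+].[O-][N+]([O-])=C[C@H](c1c(OC)cc(/C=C/c2ccccc2)oc1=O)[C@@H](C(C)C)C=C | intermediate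
13 | (2S,3S)-2-{4-methoxy-2-oxo-6-[(E)-2-phenylethenyl]-2H-pyran-3-yl}-3-(propan-2-yl)pent-4-enal | O=C[C@H](c1c(OC)cc(/C=C/c2ccccc2)oc1=O)[C@@H](C(C)C)C=C | intermediate
14 | 3-[(2Z,4R,5S)-2-iodo-5-(propan-2-yl)hepta-2,6-dien-4-yl]-4-methoxy-6-[(E)-2-phenylethenyl]-2H-pyran-2-one | C/C(I)=C/[C@H](c1c(OC)cc(/C=C/c2ccccc2)oc1=O)[C@@H](C(C)C)C=C | intermediate
15 | 3-[(2Z,4R,5R)-7-(9-borabicyclo[3.3.1]nonan-9-yl)-2-iodo-5-(propan-2-yl)hept-2-en-4-yl]-4-methoxy-6-[(E)-2-phenylethenyl]-2H-pyran-2-one | C/C(I)=C/[C@H](c1c(OC)cc(/C=C/c2ccccc2)oc1=O)[C@@H](C(C)C)CCB1C2CCCC1CCC2 | intermediate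
16 | 4-methoxy-3-[(1R,6R)-3-methyl-6-(propan-2-yl)cyclohex-2-en-1-yl]-6-[(E)-2-phenylethenyl]-2H-pyran-2-one | CC1=C[C@H](c2c(OC)cc(/C=C/c3ccccc3)oc2=O)[C@@H](C(C)C)CC1 | intermediate
17 | lithium 3-[(1R,6R)-3-methyl-6-(propan-2-yl)cyclohex-2-en-1-yl]-2-oxo-6-[(E)-2-phenylethenyl]-2H-pyran-4-olate | [Li+].CC1=C[C@H](c2c([O-])cc(/C=C/c3ccccc3)oc2=O)[C@@H](C(C)C)CC1 | intermediate
18 | 4-hydroxy-3-[(1R,6R)-3-methyl-6-(propan-2-yl)cyclohex-2-en-1-yl]-6-[(E)-2-phenylethenyl]-2H-pyran-2-one | CC1=C[C@H](c2c(O)cc(/C=C/c3ccccc3)oc2=O)[C@@H](C(C)C)CC1 | target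

**Step count**

Total: 8 steps. Longest linear sequence: 8 steps, from 1 to 18.

**Steps most likely to fail**

1. Step 6 (iodo-olefination). What may go wrong: the basic ylide deprotonates the doubly activated C3'–H of 13 and C3' epimerises; the Z/E selectivity may also erode, or the ylide may lose iodine. Fallback, from 13 back to 16: a Ramirez dibromo-olefination (CBr4, PPh3, CH2Cl2, 0 °C), which needs no strong base, would give 1,1-dibromoalkene F1. A palladium-catalysed trans-selective Negishi monomethylation (Me2Zn, PdCl2(DPEphos) [DPEphos = bis(2-diphenylphosphinophenyl) ether], THF, 0 °C to rt) should replace only the bromine trans to C3' and give (Z)-2-bromoalkene F2, the bromo analogue of 14. Hydroboration with 9-BBN would then give B-alkyl-9-BBN borane F3, which under the palladium conditions of step 7 should close the same C6'–C1' bond and rejoin the route at 16.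

2. Step 5 (Nef reaction). What may go wrong: reduction stops at the oxime, methoxide attacks the pyranone during nitronate formation, or the α-pyranonyl aldehyde epimerises in the ammonium acetate buffer. Fallback, from 11 back to 13: oxidation of the primary nitro group with NaNO2 and AcOH in DMSO at 35 °C would give carboxylic acid F4. Activation with isobutyl chloroformate and N-methylmorpholine (THF, −15 °C) gives isobutyl carbonic mixed anhydride F5, which NaBH4 reduces to primary alcohol F6. Oxidation with Dess–Martin periodinane buffered with NaHCO3 then delivers 13 under anhydrous, non-basic conditions immediately before step 6.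

3. Step 7 (ring closure). What may go wrong: transmetallation of the alkylborate is slow, so the alkenylpalladium iodide is lost by protodeiodination, or aqueous carbonate opens the pyranone. Fallback, from 14 back to 16: a base-free Negishi closure of the same bond. Hydroboration with 9-BBN (borane 15) and oxidation with NaBO3·4H2O would give primary alcohol F7. An Appel reaction (I2, PPh3, imidazole, CH2Cl2) converts it into diiodide F8. Zinc dust with LiCl in THF should insert only into the C(sp3)–I bond to give alkylzinc iodide F9, which Pd(PPh3)4 cyclises onto the alkenyl iodide to give 16.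

**Further compounds**

F1 | step 6 | 3-[(3R,4S)-1,1-dibromo-4-(propan-2-yl)hexa-1,5-dien-3-yl]-4-methoxy-6-[(E)-2-phenylethenyl]-2H-pyran-2-one | BrC(Br)=C[C@H](c1c(OC)cc(/C=C/c2ccccc2)oc1=O)[C@@H](C(C)C)C=C
F2 | step 6 | 3-[(2Z,4R,5S)-2-bromo-5-(propan-2-yl)hepta-2,6-dien-4-yl]-4-methoxy-6-[(E)-2-phenylethenyl]-2H-pyran-2-one | C/C(Br)=C/[C@H](c1c(OC)cc(/C=C/c2ccccc2)oc1=O)[C@@H](C(C)C)C=C
F3 | step 6 | 3-[(2Z,4R,5R)-7-(9-borabicyclo[3.3.1]nonan-9-yl)-2-bromo-5-(propan-2-yl)hept-2-en-4-yl]-4-methoxy-6-[(E)-2-phenylethenyl]-2H-pyran-2-one | C/C(Br)=C/[C@H](c1c(OC)cc(/C=C/c2ccccc2)oc1=O)[C@@H](C(C)C)CCB1C2CCCC1CCC2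
F4 | step 5 | (2S,3S)-2-{4-methoxy-2-oxo-6-[(E)-2-phenylethenyl]-2H-pyran-3-yl}-3-(propan-2-yl)pent-4-enoic acid | OC(=O)[C@H](c1c(OC)cc(/C=C/c2ccccc2)oc1=O)[C@@H](C(C)C)C=C
F5 | step 5 | (2S,3S)-2-{4-methoxy-2-oxo-6-[(E)-2-phenylethenyl]-2H-pyran-3-yl}-3-(propan-2-yl)pent-4-enoic 2-methylpropyl carbonic anhydride | CC(C)COC(=O)OC(=O)[C@H](c1c(OC)cc(/C=C/c2ccccc2)oc1=O)[C@@H](C(C)C)C=C
F6 | step 5 | 3-[(2S,3S)-1-hydroxy-3-(propan-2-yl)pent-4-en-2-yl]-4-methoxy-6-[(E)-2-phenylethenyl]-2H-pyran-2-one | OC[C@H](c1c(OC)cc(/C=C/c2ccccc2)oc1=O)[C@@H](C(C)C)C=C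
F7 | step 7 | 3-[(2Z,4R,5R)-7-hydroxy-2-iodo-5-(propan-2-yl)hept-2-en-4-yl]-4-methoxy-6-[(E)-2-phenylethenyl]-2H-pyran-2-one | C/C(I)=C/[C@H](c1c(OC)cc(/C=C/c2ccccc2)oc1=O)[C@@H](C(C)C)CCO
F8 | step 7 | 3-[(2Z,4R,5R)-2,7-diiodo-5-(propan-2-yl)hept-2-en-4-yl]-4-methoxy-6-[(E)-2-phenylethenyl]-2H-pyran-2-one | C/C(I)=C/[C@H](c1c(OC)cc(/C=C/c2ccccc2)oc1=O)[C@@H](C(C)C)CCI
F9 | step 7 | {(3R,4R,5Z)-6-iodo-4-{4-methoxy-2-oxo-6-[(E)-2-phenylethenyl]-2H-pyran-3-yl}-3-(propan-2-yl)hept-5-en-1-yl}zinc iodide | C/C(I)=C/[C@H](c1c(OC)cc(/C=C/c2ccccc2)oc1=O)[C@@H](C(C)C)CC[Zn]I
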